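**Assumption:** the SMILES is read literally: the oxirane is (14S,15R) with the two long chains cis on the ring, and all four methyl-bearing centres are R as in natural phytol; natural (E,7R,11R)-phytol and L-malic acid are taken as catalogue materials.

## Retrosynthetic overview

1. The oxirane (the only ring, formed last) comes from the (14S,15S)-diol by mesylation of the secondary OH and invertive closure at C15.
2. C13–C14 comes from chelation-controlled addition of a phytol-derived C16 Grignard reagent to an (S)-α-hydroxy methyl ketone; the C14 methyl comes from MeLi on a dioxolanone.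
3. C16–C17, the junction of the two halves, comes from a visible-light decarboxylative allyl transfer inside the phytyl ester of L-malic acid acetonide, with the E-olefin of phytol carried through intact.
4. Sources: natural phytol (used twice) and L-malic acid (supplies C14–C16 and the C15 stereocentre; its distal carboxyl leaves as CO2).
5. Numbering (lycopane): oxirane C14 (quaternary) and C15 (CH), junction C16–C17, olefin C18=C19.

## Route

**Step 1**
Reactants: 1 L-malic acid, (S)-2-hydroxybutanedioic acid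
Product: 2 (S)-2-(2,2-dimethyl-5-oxo-1,3-dioxolan-4-yl)acetic acid
Conditions: 2,2-dimethoxypropane (3 equiv), TsOH·H2O (1 mol%), 25 °C, 3 h; crystallise
Reagents that add atoms: 2,2-dimethoxypropane, COC(C)(C)OC
Why: Acid-catalysed transacetalisation closes the five-membered dioxolanone on the α-hydroxy acid unit only, leaving the distal CO2H free and the (S) centre untouched.

**Step 2**
Reactants: 2 (S)-2-(2,2-dimethyl-5-oxo-1,3-dioxolan-4-yl)acetic acid; 3 natural phytol, (2E,7R,11R)-3,7,11,15-tetramethylhexadec-2-en-1-ol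
Product: 4 (2E,7R,11R)-3,7,11,15-tetramethylhexadec-2-en-1-yl 2-[(4S)-2,2-dimethyl-5-oxo-1,3-dioxolan-4-yl]acetate
Conditions: DCC (1.1 equiv), 4-(dimethylamino)pyridine (5 mol%), CH2Cl2, 0 → 25 °C
Reagents that add atoms: none
Why: Steglich esterification of a primary allylic alcohol under near-neutral conditions touches neither the E-olefin nor the dioxolanone nor C15.

**Step 3**
Reactants: 4 phytyl ester of the malic acetonide acid
Product: 5 (5S)-2,2-dimethyl-5-[(3E,8R,12R)-4,8,12,16-tetramethylheptadec-3-en-1-yl]-1,3-dioxolan-4-one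
Conditions: Pd2(dba)3 (2.5 mol%), Xantphos (6 mol%), Ir[dF(CF3)ppy]2(dtbbpy)PF6 (2 mol%), DMA/PhCF3 2:1 (0.05 M, degassed), 450 nm LEDs, 25 °C
Reagents that add atoms: none
Why: Proposed new method: a light-driven decarboxylative allyl transfer ("ester contraction") of an unstabilised primary alkanoate, in which zerovalent palladium ionises the allylic C–O bond of 4 to an (η3-phytyl)palladium cation/carboxylate ion pair, the photoexcited iridium complex oxidises the carboxylate by one electron, CO2 is lost, the primary C16 radical is captured by the divalent allylpalladium cation to give a trivalent alkyl(allyl)palladium that, after reduction by the reduced photocatalyst, reductively eliminates C16–C17 at the unsubstituted allyl terminus and returns zerovalent palladium; the E geometry should survive because syn/anti exchange at the 3,3-disubstituted terminus would need a tertiary σ-allyl, and C15 (β to the radical, no base present) is not touched; closest known reaction type: dual photoredox/palladium decarboxylative allylation of allyl esters of α-amino and arylacetic acids (stabilised radicals) and radical allylic alkylation through π-allylpalladium.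

**Step 4**
Reactants: 5 (5S)-dioxolanone
Product: 7 (3S,6E,11R,15R)-3-hydroxy-7,11,15,19-tetramethylicos-6-en-2-one, via lithium hemiketal alkoxide 6 (not isolated)
Conditions: MeLi (1.05 equiv), THF, −78 °C, 30 min; then pH 7 phosphate buffer, −78 → 0 °C
Reagents that add atoms: methyllithium, [Li]C
Why: The dioxolanone behaves as a lactone, so one MeLi adds to give a tetrahedral lithium alkoxide that holds at −78 °C and collapses only on aqueous quench with loss of acetone (organolithium mono-addition to a lactone-type acyl group), giving the α-hydroxy methyl ketone without over-addition or erosion at C15.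

**Step 5**
Reactants: 3 natural phytol
Product: 8 (6R,10R)-6,10,14-trimethylpentadecan-2-one (phytone)
Conditions: O3, CH2Cl2, −78 °C; then Me2S, −78 → 25 °C
Reagents that add atoms: ozone, [O-][O+]=O
Why: Ozonolysis with reductive work-up cleaves the only olefin to the methyl ketone and leaves both remote methyl stereocentres untouched.

**Step 6**
Reactants: 8 phytone
Product: 10 (4R,8R)-4,8,12-trimethyltridecan-1-ol, via alkyl acetate 9 (not isolated)
Conditions: mCPBA (1.5 equiv), CF3CO2H (20 mol%), CH2Cl2, 25 °C, dark; then MeOH, TsOH·H2O (10 mol%), 45 °C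
Reagents that add atoms: meta-chloroperbenzoic acid, OOC(=O)c1cccc(Cl)c1
Why: Baeyer–Villiger oxidation in which the primary alkyl group migrates in preference to methyl gives the acetate of the C16 alcohol, which acid-catalysed methanolysis frees in the same flask.

**Step 7**
Reactants: 10 (4R,8R)-4,8,12-trimethyltridecan-1-ol
Product: 11 (4R,8R)-1-bromo-4,8,12-trimethyltridecane
Conditions: CBr4 (1.2 equiv), PPh3 (1.25 equiv), CH2Cl2, 0 → 25 °C
Reagents that add atoms: carbon tetrabromide, BrC(Br)(Br)Br
Why: Appel bromination of an unhindered primary alcohol proceeds under neutral conditions with no stereocentre near the reacting carbon.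

**Step 8**
Reactants: 7 (S)-α-hydroxy methyl ketone; 11 C16 bromide
Product: 14 (6R,10R,14S,15S,18E,23R,27R)-2,6,10,14,19,23,27,31-octamethyldotriacont-18-ene-14,15-diol, via Grignard reagent 12 (not isolated), via chloromagnesium alkoxide 13 (not isolated)
Conditions: 11, Mg turnings, Et2O, 35 °C (gives 12); 7, t-BuMgCl (1.0 equiv), Et2O/CH2Cl2, −78 °C (gives 13); then 12 (1.5 equiv), −78 → −40 °C; sat. aq. NH4Cl
Reagents that add atoms: none
Why: Cram cyclic-chelate (chelation-controlled) Grignard addition, in which magnesium locks the C15 alkoxide and the C14 carbonyl in a five-membered chelate and the chain adds from the face bearing the C15 hydrogen, sets (14S) from the malic-acid-derived (15S) centre.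

**Step 9**
Reactants: 14 (14S,15S)-diol
Product: 16 target, (2S,3R)-2-methyl-3-[(3E,8R,12R)-4,8,12,16-tetramethylheptadec-3-en-1-yl]-2-[(4R,8R)-4,8,12-trimethyltridecyl]oxirane, via secondary mesylate 15 (not isolated)
Conditions: MsCl (1.2 equiv), Et3N (2 equiv), CH2Cl2, −10 °C; then MeOH, K2CO3 (3 equiv), 25 °C
Reagents that add atoms: none
Why: Selective sulfonylation of the secondary alcohol followed by intramolecular Williamson (SN2) closure by the tertiary alkoxide inverts C15 from S to R while C14 stays S, which puts the two long chains cis on the oxirane.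

## Compound list

1 | L-malic acid, (S)-2-hydroxybutanedioic acid | O[C@@H](CC(=O)O)C(=O)O | starting material
2 | (S)-2-(2,2-dimethyl-5-oxo-1,3-dioxolan-4-yl)acetic acid | CC1(C)O[C@@H](CC(=O)O)C(=O)O1 | intermediate
3 | natural phytol, (2E,7R,11R)-3,7,11,15-tetramethylhexadec-2-en-1-ol | C/C(=C\CO)CCC[C@H](C)CCC[C@H](C)CCCC(C)C | starting material
4 | (2E,7R,11R)-3,7,11,15-tetramethylhexadec-2-en-1-yl 2-[(4S)-2,2-dimethyl-5-oxo-1,3-dioxolan-4-yl]acetate | C/C(=C\COC(=O)C[C@@H]1OC(C)(C)OC1=O)CCC[C@H](C)CCC[C@H](C)CCCC(C)C | intermediate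
5 | (5S)-2,2-dimethyl-5-[(3E,8R,12R)-4,8,12,16-tetramethylheptadec-3-en-1-yl]-1,3-dioxolan-4-one | C/C(=C\CC[C@@H]1OC(C)(C)OC1=O)CCC[C@H](C)CCC[C@H](C)CCCC(C)C | intermediate
6 | lithium (5S)-2,2,4-trimethyl-5-[(3E,8R,12R)-4,8,12,16-tetramethylheptadec-3-en-1-yl]-1,3-dioxolan-4-olate (both C4 epimers) | C/C(=C\CC[C@@H]1OC(C)(C)OC1(C)[O-])CCC[C@H](C)CCC[C@H](C)CCCC(C)C.[Li+] | intermediate
7 | (3S,6E,11R,15R)-3-hydroxy-7,11,15,19-tetramethylicos-6-en-2-one | C/C(=C\CC[C@H](O)C(C)=O)CCC[C@H](C)CCC[C@H](C)CCCC(C)C | intermediate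
8 | (6R,10R)-6,10,14-trimethylpentadecan-2-one | CC(=O)CCC[C@H](C)CCC[C@H](C)CCCC(C)C | intermediate
9 | (4R,8R)-4,8,12-trimethyltridecyl acetate | CC(=O)OCCC[C@H](C)CCC[C@H](C)CCCC(C)C | intermediate
10 | (4R,8R)-4,8,12-trimethyltridecan-1-ol | OCCC[C@H](C)CCC[C@H](C)CCCC(C)C | intermediate
11 | (4R,8R)-1-bromo-4,8,12-trimethyltridecane | BrCCC[C@H](C)CCC[C@H](C)CCCC(C)C | intermediate
12 | [(4R,8R)-4,8,12-trimethyltridecyl]magnesium bromide | Br[Mg]CCC[C@H](C)CCC[C@H](C)CCCC(C)C | intermediate
13 | chloromagnesium (3S,6E,11R,15R)-7,11,15,19-tetramethyl-2-oxoicos-6-en-3-olate | C/C(=C\CC[C@H](O[Mg]Cl)C(C)=O)CCC[C@H](C)CCC[C@H](C)CCCC(C)C | intermediate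
14 | (6R,10R,14S,15S,18E,23R,27R)-2,6,10,14,19,23,27,31-octamethyldotriacont-18-ene-14,15-diol | C/C(=C\CC[C@H](O)[C@@](C)(O)CCC[C@H](C)CCC[C@H](C)CCCC(C)C)CCC[C@H](C)CCC[C@H](C)CCCC(C)C | intermediate
15 | (6R,10R,14S,15S,18E,23R,27R)-14-hydroxy-2,6,10,14,19,23,27,31-octamethyldotriacont-18-en-15-yl methanesulfonate | C/C(=C\CC[C@H](OS(C)(=O)=O)[C@@](C)(O)CCC[C@H](C)CCC[C@H](C)CCCC(C)C)CCC[C@H](C)CCC[C@H](C)CCCC(C)C | intermediate
16 | (2S,3R)-2-methyl-3-[(3E,8R,12R)-4,8,12,16-tetramethylheptadec-3-en-1-yl]-2-[(4R,8R)-4,8,12-trimethyltridecyl]oxirane (CNP0229802.1) | C/C(=C\CC[C@H]1O[C@@]1(C)CCC[C@H](C)CCC[C@H](C)CCCC(C)C)CCC[C@H](C)CCC[C@H](C)CCCC(C)C | target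

## Step count and risks

Total steps: 9 (8 if acid 2, itself a catalogue compound, is bought).
Longest linear sequence: 6 (steps 1, 2, 3, 4, 8, 9 from L-malic acid; either phytol branch is 5).

**Risk 1 – step 3 (the new photochemical allyl transfer).** The likely failure modes are sluggish oxidation of the unstabilised carboxylate, ligand oxidation, phytadiene formation from the allylpalladium, or branched and Z isomers. The fallback uses only known chemistry, sets out from 1 and 3 and comes back at 5. L-Malic acid 1 is esterified (MeOH, SOCl2) to dimethyl (2S)-2-hydroxybutanedioate F1, and phytol 3 is converted (PBr3, Et2O, −10 °C) into (2E,7R,11R)-1-bromo-3,7,11,15-tetramethylhexadec-2-ene F2. Fráter–Seebach alkylation of the dilithio alkoxide-enolate of F1 (LiN(SiMe3)2, 2.2 equiv, THF, −78 → −20 °C) with F2 forms the C16–C17 bond by SN2 attack at the primary allylic carbon, with the E-olefin kept, and gives dimethyl (2S,3R)-2-hydroxy-3-[(2E,7R,11R)-3,7,11,15-tetramethylhexadec-2-en-1-yl]butanedioate F3. Saponification (LiOH, THF/H2O) gives (2S,3R)-2-hydroxy-3-[(2E,7R,11R)-3,7,11,15-tetramethylhexadec-2-en-1-yl]butanedioic acid F4. 2,2-Dimethoxypropane/TsOH ties up the α-hydroxy acid as (2R,4E,9R,13R)-2-[(4S)-2,2-dimethyl-5-oxo-1,3-dioxolan-4-yl]-5,9,13,17-tetramethyloctadec-4-enoic acid F5. The free carboxyl is converted (DCC, N-hydroxypyridine-2-thione, CH2Cl2, dark) into the 2-thioxopyridin-1(2H)-yl ester of F5 (Barton ester) F6, which is photolysed directly with Bu3SnH (tungsten lamp, benzene, 25 °C). This Barton reductive decarboxylation removes the extra carboxyl, erases the C16 stereocentre and delivers 5.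

**Risk 2 – step 4 (mono-addition of MeLi to the dioxolanone).** The risks are early collapse with over-addition, or α-ketol isomerisation on work-up. The fallback sets out from 5 and comes back at 7. The dioxolanone 5 is opened with MeNH(OMe)·HCl/i-PrMgCl (THF, −20 °C) to the Weinreb amide (2S,5E,10R,14R)-2-hydroxy-N-methoxy-N,6,10,14,18-pentamethylnonadec-5-enamide F7, which is isolated. F7 is treated with MeMgBr (3 equiv, THF, 0 °C); the stable chelated tetrahedral intermediate prevents over-addition and gives 7 on quench.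

**Risk 3 – step 8 (chelation-controlled addition to the free α-hydroxy ketone).** The risks are enolisation toward the methyl group or insufficient diastereoselectivity with the alkoxide chelate. The fallback sets out from 7 and comes back at 14. Ketone 7 is protected with 4-methoxybenzyl trichloroacetimidate (cat. camphorsulfonic acid, CH2Cl2) as (3S,6E,11R,15R)-3-[(4-methoxyphenyl)methoxy]-7,11,15,19-tetramethylicos-6-en-2-one F8. Grignard reagent 12 is added to the bidentate ether chelate of F8 (MgBr2·OEt2, CH2Cl2, −78 °C) to give (6R,10R,14S,15S,18E,23R,27R)-15-[(4-methoxyphenyl)methoxy]-2,6,10,14,19,23,27,31-octamethyldotriacont-18-en-14-ol F9. DDQ (CH2Cl2/pH 7 buffer) removes the ether and gives 14.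

## Further compounds

F1 | step 3 | dimethyl (2S)-2-hydroxybutanedioate | COC(=O)C[C@H](O)C(=O)OC
F2 | step 3 | (2E,7R,11R)-1-bromo-3,7,11,15-tetramethylhexadec-2-ene | C/C(=C\CBr)CCC[C@H](C)CCC[C@H](C)CCCC(C)C
F3 | step 3 | dimethyl (2S,3R)-2-hydroxy-3-[(2E,7R,11R)-3,7,11,15-tetramethylhexadec-2-en-1-yl]butanedioate | COC(=O)[C@@H](O)[C@@H](C/C=C(\C)CCC[C@H](C)CCC[C@H](C)CCCC(C)C)C(=O)OC
F4 | step 3 | (2S,3R)-2-hydroxy-3-[(2E,7R,11R)-3,7,11,15-tetramethylhexadec-2-en-1-yl]butanedioic acid | OC(=O)[C@@H](O)[C@@H](C/C=C(\C)CCC[C@H](C)CCC[C@H](C)CCCC(C)C)C(=O)O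
F5 | step 3 | (2R,4E,9R,13R)-2-[(4S)-2,2-dimethyl-5-oxo-1,3-dioxolan-4-yl]-5,9,13,17-tetramethyloctadec-4-enoic acid | CC1(C)O[C@@H]([C@@H](C/C=C(\C)CCC[C@H](C)CCC[C@H](C)CCCC(C)C)C(=O)O)C(=O)O1
F6 | step 3 | 2-thioxopyridin-1(2H)-yl (2R,4E,9R,13R)-2-[(4S)-2,2-dimethyl-5-oxo-1,3-dioxolan-4-yl]-5,9,13,17-tetramethyloctadec-4-enoate | CC1(C)O[C@@H]([C@@H](C/C=C(\C)CCC[C@H](C)CCC[C@H](C)CCCC(C)C)C(=O)On2ccccc2=S)C(=O)O1
F7 | step 4 | (2S,5E,10R,14R)-2-hydroxy-N-methoxy-N,6,10,14,18-pentamethylnonadec-5-enamide | C/C(=C\CC[C@H](O)C(=O)N(C)OC)CCC[C@H](C)CCC[C@H](C)CCCC(C)C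
F8 | step 8 | (3S,6E,11R,15R)-3-[(4-methoxyphenyl)methoxy]-7,11,15,19-tetramethylicos-6-en-2-one | C/C(=C\CC[C@H](OCc1ccc(OC)cc1)C(C)=O)CCC[C@H](C)CCC[C@H](C)CCCC(C)C
F9 | step 8 | (6R,10R,14S,15S,18E,23R,27R)-15-[(4-methoxyphenyl)methoxy]-2,6,10,14,19,23,27,31-octamethyldotriacont-18-en-14-ol | C/C(=C\CC[C@H](OCc1ccc(OC)cc1)[C@@](C)(O)CCC[C@H](C)CCC[C@H](C)CCCC(C)C)CCC[C@H](C)CCC[C@H](C)CCCC(C)C
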